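**Plan**

- Retrosynthesis cuts, in order: the six aryl O–Si bonds; the two cyclohexene bonds C-3''–C-4'' and C-5''–C-6'' ([4+2]), giving a 2'-hydroxychalcone dienophile and a 6-dienyl flavanone; the aryl–dienyl bond at C-6 (Stille) and C-6–I; the flavanone C-3–C-4 bond; and the aryl-O–C(vinyl) bond.
- Enabling feature: in the open precursor the formyl carbon on ring A (future C-4) is ortho to the oxygen (future O-1) that carries a 1,1-disubstituted enol ether C(aryl)=CH2 (future C-2 and C-3). The other ortho OH (future 5-OH) hydrogen-bonds the formyl oxygen and so turns the formyl C–H toward the CH2 terminus.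
- Forward: ring C is closed first by enantioselective intramolecular hydroacylation (acyl carbon onto CH2). Then come iodination at C-6 (ortho to the free 5-OH), Stille attachment of the myrcene-type diene, the exo [4+2] that closes the cyclohexene, and buffered global desilylation.
- Stereochemistry: C-2 (S) comes from the chiral rhodium–bisphosphine catalyst. C-3'', C-4'' and C-5'' come from a boron/VANOL-promoted exo cycloaddition of the E-diene with the E-chalcone (trans,trans; absolute sense from the ligand). All steps after ring C closure are base-free or buffered, so C-2 is not scrambled.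

Key step: step 5

Remark: the DTBM-SEGPHOS enantiomer in step 5 is the one that gives the configuration drawn. The sense of induction of (S)-VANOL in step 16 on these substrates is assumed; both ligands are available in either enantiomeric form, so the opposite sense in step 16 would be corrected by exchanging the ligand enantiomer.

Cyclohexene locants used below: C-1'' carries the 4-methylpent-3-enyl chain, C-2'' is the vinylic CH, C-3'' carries chromanone C-6, C-4'' the aroyl group, C-5'' the aryl group, C-6'' is CH2.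

**Step 1**
Reactants: 1 2,4,6-trihydroxybenzaldehyde
Product: 2 2,6-dihydroxy-4-[(triisopropylsilyl)oxy]benzaldehyde
Conditions: TIPSCl (1.0 equiv), imidazole, DMF, 0 °C
Reagents that add atoms: chlorotriisopropylsilane, CC(C)[Si](Cl)(C(C)C)C(C)C
Why: Regioselective O-silylation, since the 4-OH is the most acidic hydroxyl and the only one not engaged with the formyl group, so one equivalent of the bulky chlorosilane should take it alone.

**Step 2**
Reactants: 3 1-(2,4-dihydroxyphenyl)ethan-1-one
Product: 4 1-{2,4-bis[(triisopropylsilyl)oxy]phenyl}ethan-1-one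
Conditions: TIPSCl (2.5 equiv), imidazole, DMAP (cat.), DMF, 50 °C
Reagents that add atoms: chlorotriisopropylsilane, CC(C)[Si](Cl)(C(C)C)C(C)C
Why: Exhaustive O-silylation, in which warming with DMAP should overcome the chelation of the 2-OH to the ketone.

**Step 3**
Reactants: 4 1-{2,4-bis[(triisopropylsilyl)oxy]phenyl}ethan-1-one
Product: 5 1-(1-bromoethenyl)-2,4-bis[(triisopropylsilyl)oxy]benzene
Conditions: P(OPh)3, Br2, CH2Cl2, −60 °C; then 4, Et3N, −60 °C to reflux
Reagents that add atoms: bromine, BrBr
Why: Conversion of an enolisable methyl ketone into its vinyl bromide with the triphenyl phosphite–bromine reagent (halophosphonium activation of the carbonyl oxygen, then loss of HBr toward the only α-carbon), in an amine-buffered medium that aryl silyl ethers should tolerate.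

**Step 4**
Reactants: 2 2,6-dihydroxy-4-[(triisopropylsilyl)oxy]benzaldehyde; 5 1-(1-bromoethenyl)-2,4-bis[(triisopropylsilyl)oxy]benzene
Product: 6 2-({1-[2,4-bis(triisopropylsilyloxy)phenyl]ethenyl}oxy)-6-hydroxy-4-(triisopropylsilyloxy)benzaldehyde
Conditions: CuI (10 mol %), N,N-dimethylglycine hydrochloride (30 mol %), Cs2CO3, 1,4-dioxane, 90 °C; 2 in slight excess
Reagents that add atoms: none
Why: Ullmann-type C–O coupling of a phenol with a vinyl bromide under monovalent copper catalysis, expected to stop at mono-vinylation because the two hydroxyls of 2 are equivalent and the remaining one becomes locked in the hydrogen bond to the formyl group.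

**Step 5**
Reactants: 6 2-({1-[2,4-bis(triisopropylsilyloxy)phenyl]ethenyl}oxy)-6-hydroxy-4-(triisopropylsilyloxy)benzaldehyde
Product: 7 (2S)-2-[2,4-bis(triisopropylsilyloxy)phenyl]-5-hydroxy-7-(triisopropylsilyloxy)-2,3-dihydro-4H-chromen-4-one
Conditions: [Rh(cod)Cl]2 (2.5 mol %), DTBM-SEGPHOS (5.5 mol %; ligand enantiomer chosen for (2S)-7), Na[B(3,5-(CF3)2C6H3)4] (5 mol %), anhydrous 1,4-dioxane, 60 °C
Reagents that add atoms: none
Why: Proposed new method: oxidative addition of the formyl C–H bond of 6 to the cationic monovalent rhodium–bisphosphine complex gives an acyl hydride of trivalent rhodium, the tethered 1,1-disubstituted enol ether inserts into Rh–H with hydride going to the oxygen- and aryl-bearing carbon and rhodium to the terminal CH2, and C–C reductive elimination from the seven-membered acyl–alkyl rhodacycle forms the C-3–C-4 bond. The closest known reaction type is the rhodium-catalysed enantioselective endo-hydroacylation of 1,1-disubstituted alkenes in ortho-allylbenzaldehydes and 2-(1-substituted vinyl)benzaldehydes to 3-substituted tetralones and indanones; an aryl 1-arylvinyl ether as the alkene is the untested element. Ring C closes in the 6-endo-trig mode, the acyl carbon bonding to the CH2 terminus. The new stereocentre C-2 is set when hydride is transferred to one enantiotopic face of the enol ether, under control of the chiral pocket of DTBM-SEGPHOS alone, since 6 is achiral. The step needs endo over exo regioselectivity and hydroacylation over decarbonylation: the 5-exo path would require a tertiary alkyl–rhodium and reductive elimination to a quaternary carbon, the 2,6-disubstituted aroyl group resists aryl migration, and the hydrogen bond from the ortho OH to the formyl oxygen turns the C–H bond toward the enol-ether arm. Neutral aprotic conditions should leave the acid-labile enol ether and the silyl ethers intact.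

**Step 6**
Reactants: 7 (2S)-2-[2,4-bis(triisopropylsilyloxy)phenyl]-5-hydroxy-7-(triisopropylsilyloxy)-2,3-dihydro-4H-chromen-4-one
Product: 8 (2S)-2-[2,4-bis(triisopropylsilyloxy)phenyl]-5-hydroxy-6-iodo-7-(triisopropylsilyloxy)-2,3-dihydro-4H-chromen-4-one
Conditions: BnMe3N ICl2 (1.05 equiv), CaCO3, CH2Cl2–MeOH, rt
Reagents that add atoms: benzyltrimethylammonium dichloroiodate, C[N+](C)(C)Cc1ccccc1.Cl[I-]Cl
Why: Electrophilic aromatic iodination directed by the free chelated 5-OH to its ortho position C-6, the usual site for 5-hydroxy-7-alkoxy flavonoids under buffered conditions, while C-8 and the bis-silylated ring B are less activated.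

**Step 7**
Reactants: 9 6-methylhept-5-en-2-one
Product: 11 6-methylhepta-1,5-dien-2-yl trifluoromethanesulfonate, via lithium enolate 10 (not isolated)
Conditions: LiN(i-Pr)2, THF, −78 °C; then PhNTf2, −78 to 0 °C
Reagents that add atoms: N-phenylbis(trifluoromethanesulfonimide), O=S(=O)(N(c1ccccc1)S(=O)(=O)C(F)(F)F)C(F)(F)F; lithium diisopropylamide, CC(C)[N-]C(C)C.[Li+] (lithium in 10 only)
Why: Kinetic deprotonation of the methyl ketone at the methyl group followed by O-triflation of the terminal enolate, a standard enol triflate synthesis.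

**Step 8**
Reactants: 11 6-methylhepta-1,5-dien-2-yl trifluoromethanesulfonate; 12 (E)-1,2-bis(tributylstannyl)ethene
Product: 13 tributyl[(1E)-7-methyl-3-methylideneocta-1,6-dien-1-yl]stannane
Conditions: Pd(PPh3)4 (5 mol %), LiCl (3 equiv), THF, 60 °C; 12 in excess (2.5 equiv)
Reagents that add atoms: none
Why: Stille coupling of a vinyl triflate at zerovalent palladium with retention of the E geometry, kept at mono-coupling by the excess of the distannane.

**Step 9**
Reactants: 8 (2S)-2-[2,4-bis(triisopropylsilyloxy)phenyl]-5-hydroxy-6-iodo-7-(triisopropylsilyloxy)-2,3-dihydro-4H-chromen-4-one; 13 tributyl[(1E)-7-methyl-3-methylideneocta-1,6-dien-1-yl]stannane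
Product: 14 (2S)-2-[2,4-bis(triisopropylsilyloxy)phenyl]-5-hydroxy-6-[(1E)-7-methyl-3-methylideneocta-1,6-dien-1-yl]-7-(triisopropylsilyloxy)-2,3-dihydro-4H-chromen-4-one
Conditions: Pd2(dba)3 (5 mol %), AsPh3 (20 mol %), CuI (20 mol %), DMF, 50 °C
Reagents that add atoms: none
Why: Stille coupling with retention of the E geometry, chosen because it is base-free (C-2 and the silyl ethers are untouched) and passes through no allyl–palladium species that the ortho 5-OH could trap.

**Step 10**
Reactants: 3 1-(2,4-dihydroxyphenyl)ethan-1-one; 15 1-bromo-3-methylbut-2-ene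
Product: 16 1-[2,4-dihydroxy-3-(3-methylbut-2-en-1-yl)phenyl]ethan-1-one
Conditions: KOH (10 % aq.), 0 °C to rt; chromatographic removal of the 5-prenyl and O-prenyl isomers
Reagents that add atoms: none
Why: Direct C-prenylation of the resorcinol dianion in water, where the carbon between the two oxygens (C-3) is the most nucleophilic site.

**Step 11**
Reactants: 16 1-[2,4-dihydroxy-3-(3-methylbut-2-en-1-yl)phenyl]ethan-1-one
Product: 17 1-[2-hydroxy-4-(methoxymethoxy)-3-(3-methylbut-2-en-1-yl)phenyl]ethan-1-one
Conditions: MOMCl (1.1 equiv), i-Pr2NEt, CH2Cl2, 0 °C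
Reagents that add atoms: chloromethyl methyl ether, COCCl
Why: Selective O-alkylation of the non-chelated 4-OH, the 2-OH being held by the hydrogen bond to the ketone.

**Step 12**
Reactants: 18 2,4-dihydroxybenzaldehyde
Product: 19 2,4-bis(methoxymethoxy)benzaldehyde
Conditions: MOMCl (3 equiv), i-Pr2NEt, CH2Cl2, reflux
Reagents that add atoms: chloromethyl methyl ether, COCCl
Why: Double MOM protection, with excess reagent and heat to alkylate the chelated 2-OH as well.

**Step 13**
Reactants: 17 1-[2-hydroxy-4-(methoxymethoxy)-3-(3-methylbut-2-en-1-yl)phenyl]ethan-1-one; 19 2,4-bis(methoxymethoxy)benzaldehyde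
Product: 20 (2E)-3-[2,4-bis(methoxymethoxy)phenyl]-1-[2-hydroxy-4-(methoxymethoxy)-3-(3-methylbut-2-en-1-yl)phenyl]prop-2-en-1-one
Conditions: KOH, EtOH–H2O, rt
Reagents that add atoms: none
Why: Claisen–Schmidt condensation, which gives the E-enone and is routine for MOM-protected 2'-hydroxychalcones.

**Step 14**
Reactants: 20 (2E)-3-[2,4-bis(methoxymethoxy)phenyl]-1-[2-hydroxy-4-(methoxymethoxy)-3-(3-methylbut-2-en-1-yl)phenyl]prop-2-en-1-one
Product: 21 (2E)-1-[2,4-dihydroxy-3-(3-methylbut-2-en-1-yl)phenyl]-3-(2,4-dihydroxyphenyl)prop-2-en-1-one (morachalcone A)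
Conditions: HCl (3 M aq.), MeOH, rt to 40 °C
Reagents that add atoms: none
Why: Acid-catalysed acetal exchange with methanol, carried out at the chalcone stage where mild acid is tolerated by the prenyl group and the enone.

**Step 15**
Reactants: 21 morachalcone A
Product: 22 (2E)-3-{2,4-bis[(tert-butyldimethylsilyl)oxy]phenyl}-1-{4-[(tert-butyldimethylsilyl)oxy]-2-hydroxy-3-(3-methylbut-2-en-1-yl)phenyl}prop-2-en-1-one
Conditions: TBSCl (3.3 equiv), imidazole, DMF, 0 °C to rt
Reagents that add atoms: tert-butylchlorodimethylsilane, CC(C)(C)[Si](C)(C)Cl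
Why: O-silylation of the three non-chelated phenols, leaving free the 2'-OH that is hydrogen-bonded to the ketone and flanked by the prenyl group, as step 16 requires.

**Step 16**
Reactants: 14 the (2S)-6-dienyl flavanone; 22 the tris-TBS 2'-hydroxychalcone
Product: 23 (2S)-2-[2,4-bis(triisopropylsilyloxy)phenyl]-6-[(3''R,4''R,5''S)-4''-{4-[(tert-butyldimethylsilyl)oxy]-2-hydroxy-3-(3-methylbut-2-en-1-yl)benzoyl}-5''-{2,4-bis[(tert-butyldimethylsilyl)oxy]phenyl}-1''-(4-methylpent-3-en-1-yl)cyclohex-1''-en-3''-yl]-5-hydroxy-7-(triisopropylsilyloxy)-2,3-dihydro-4H-chromen-4-one (all-trans adduct)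
Conditions: B(OPh)3 (2.2 equiv), (S)-VANOL (2.2 equiv), 4 Å MS, THF then PhCF3, rt to 40 °C; aqueous work-up; chromatographic removal of the endo diastereomer
Reagents that add atoms: none
Why: Boron-promoted asymmetric Diels–Alder reaction of a 2'-hydroxychalcone, in which boron bound to the 2'-phenolate and the carbonyl oxygen within the VANOL borate activates the enone and shields one face, the CH2 terminus of the 1-aryl-3-alkyl diene bonds to the β-carbon (C-5'') and the aryl-bearing terminus to the α-carbon (C-4''), the E-chalcone fixes the 4'',5''-trans and the exo approach of the E-diene the 3'',4''-trans relationship, the ligand sets the absolute sense, and the second equivalent of borate occupies the 5-OH/4-ketone site of 14.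

**Step 17**
Reactants: 23 the hexasilyl all-trans adduct
Product: 24 the target, (2S)-2-(2,4-dihydroxyphenyl)-6-[(3''R,4''R,5''S)-4''-[2,4-dihydroxy-3-(3-methylbut-2-en-1-yl)benzoyl]-5''-(2,4-dihydroxyphenyl)-1''-(4-methylpent-3-en-1-yl)cyclohex-1''-en-3''-yl]-5,7-dihydroxy-2,3-dihydro-4H-chromen-4-one
Conditions: Bu4NF (7 equiv), AcOH (7 equiv), THF, 0 °C to rt
Reagents that add atoms: none
Why: Fluoride cleavage of the six aryl silyl ethers, buffered with acetic acid so that neither phenoxide-triggered opening of the flavanone (loss of C-2 configuration) nor acid-induced prenyl cyclisation or ketalisation should occur.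

**Compound list**

1 | 2,4,6-trihydroxybenzaldehyde | O=Cc1c(O)cc(O)cc1O | starting material
2 | 2,6-dihydroxy-4-[(triisopropylsilyl)oxy]benzaldehyde | O=Cc1c(O)cc(O[Si](C(C)C)(C(C)C)C(C)C)cc1O | intermediate
3 | 1-(2,4-dihydroxyphenyl)ethan-1-one | CC(=O)c1ccc(O)cc1O | starting material
4 | 1-{2,4-bis[(triisopropylsilyl)oxy]phenyl}ethan-1-one | CC(=O)c1ccc(O[Si](C(C)C)(C(C)C)C(C)C)cc1O[Si](C(C)C)(C(C)C)C(C)C | intermediate
5 | 1-(1-bromoethenyl)-2,4-bis[(triisopropylsilyl)oxy]benzene | C=C(Br)c1ccc(O[Si](C(C)C)(C(C)C)C(C)C)cc1O[Si](C(C)C)(C(C)C)C(C)C | intermediate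
6 | 2-({1-[2,4-bis(triisopropylsilyloxy)phenyl]ethenyl}oxy)-6-hydroxy-4-(triisopropylsilyloxy)benzaldehyde | O=Cc1c(O)cc(O[Si](C(C)C)(C(C)C)C(C)C)cc1OC(=C)c1ccc(O[Si](C(C)C)(C(C)C)C(C)C)cc1O[Si](C(C)C)(C(C)C)C(C)C | intermediate
7 | (2S)-2-[2,4-bis(triisopropylsilyloxy)phenyl]-5-hydroxy-7-(triisopropylsilyloxy)-2,3-dihydro-4H-chromen-4-one | O=C1C[C@@H](c2ccc(O[Si](C(C)C)(C(C)C)C(C)C)cc2O[Si](C(C)C)(C(C)C)C(C)C)Oc2cc(O[Si](C(C)C)(C(C)C)C(C)C)cc(O)c21 | intermediate
8 | (2S)-2-[2,4-bis(triisopropylsilyloxy)phenyl]-5-hydroxy-6-iodo-7-(triisopropylsilyloxy)-2,3-dihydro-4H-chromen-4-one | O=C1C[C@@H](c2ccc(O[Si](C(C)C)(C(C)C)C(C)C)cc2O[Si](C(C)C)(C(C)C)C(C)C)Oc2cc(O[Si](C(C)C)(C(C)C)C(C)C)c(I)c(O)c21 | intermediate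
9 | 6-methylhept-5-en-2-one | CC(=O)CCC=C(C)C | starting material
10 | lithium 6-methylhepta-1,5-dien-2-olate | [Li]OC(=C)CCC=C(C)C | intermediate (not isolated)
11 | 6-methylhepta-1,5-dien-2-yl trifluoromethanesulfonate | C=C(OS(=O)(=O)C(F)(F)F)CCC=C(C)C | intermediate
12 | (E)-1,2-bis(tributylstannyl)ethene | CCCC[Sn](CCCC)(CCCC)/C=C/[Sn](CCCC)(CCCC)CCCC | starting material
13 | tributyl[(1E)-7-methyl-3-methylideneocta-1,6-dien-1-yl]stannane | CCCC[Sn](CCCC)(CCCC)/C=C/C(=C)CCC=C(C)C | intermediate
14 | (2S)-2-[2,4-bis(triisopropylsilyloxy)phenyl]-5-hydroxy-6-[(1E)-7-methyl-3-methylideneocta-1,6-dien-1-yl]-7-(triisopropylsilyloxy)-2,3-dihydro-4H-chromen-4-one | O=C1C[C@@H](c2ccc(O[Si](C(C)C)(C(C)C)C(C)C)cc2O[Si](C(C)C)(C(C)C)C(C)C)Oc2cc(O[Si](C(C)C)(C(C)C)C(C)C)c(/C=C/C(=C)CCC=C(C)C)c(O)c21 | intermediate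
15 | 1-bromo-3-methylbut-2-ene | CC(C)=CCBr | starting material
16 | 1-[2,4-dihydroxy-3-(3-methylbut-2-en-1-yl)phenyl]ethan-1-one | CC(=O)c1ccc(O)c(CC=C(C)C)c1O | intermediate
17 | 1-[2-hydroxy-4-(methoxymethoxy)-3-(3-methylbut-2-en-1-yl)phenyl]ethan-1-one | CC(=O)c1ccc(OCOC)c(CC=C(C)C)c1O | intermediate
18 | 2,4-dihydroxybenzaldehyde | O=Cc1ccc(O)cc1O | starting material
19 | 2,4-bis(methoxymethoxy)benzaldehyde | O=Cc1ccc(OCOC)cc1OCOC | intermediate
20 | (2E)-3-[2,4-bis(methoxymethoxy)phenyl]-1-[2-hydroxy-4-(methoxymethoxy)-3-(3-methylbut-2-en-1-yl)phenyl]prop-2-en-1-one | COCOc1ccc(/C=C/C(=O)c2ccc(OCOC)c(CC=C(C)C)c2O)c(OCOC)c1 | intermediate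
21 | morachalcone A | O=C(/C=C/c1ccc(O)cc1O)c1ccc(O)c(CC=C(C)C)c1O | intermediate
22 | (2E)-3-{2,4-bis[(tert-butyldimethylsilyl)oxy]phenyl}-1-{4-[(tert-butyldimethylsilyl)oxy]-2-hydroxy-3-(3-methylbut-2-en-1-yl)phenyl}prop-2-en-1-one | O=C(/C=C/c1ccc(O[Si](C)(C)C(C)(C)C)cc1O[Si](C)(C)C(C)(C)C)c1ccc(O[Si](C)(C)C(C)(C)C)c(CC=C(C)C)c1O | intermediate
23 | hexasilyl all-trans adduct, (2S,3''R,4''R,5''S) | CC(C)=CCCC1=C[C@@H](c2c(O[Si](C(C)C)(C(C)C)C(C)C)cc3c(c2O)C(=O)C[C@@H](c2ccc(O[Si](C(C)C)(C(C)C)C(C)C)cc2O[Si](C(C)C)(C(C)C)C(C)C)O3)[C@H](C(=O)c2ccc(O[Si](C)(C)C(C)(C)C)c(CC=C(C)C)c2O)[C@@H](c2ccc(O[Si](C)(C)C(C)(C)C)cc2O[Si](C)(C)C(C)(C)C)C1 | intermediate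
24 | target, (2S,3''R,4''R,5''S) | CC(C)=CCCC1=C[C@@H](c2c(O)cc3c(c2O)C(=O)C[C@@H](c2ccc(O)cc2O)O3)[C@H](C(=O)c2ccc(O)c(CC=C(C)C)c2O)[C@@H](c2ccc(O)cc2O)C1 | target

**Count and risks**

Total step count: 17. Longest linear sequence: 8 steps (3 → 4 → 5 → 6 → 7 → 8 → 14 → 23 → 24; steps 2, 3, 4, 5, 6, 9, 16, 17).

Steps most likely to fail:

1. Step 5 (Proposed new method). What may go wrong: decarbonylation of the acyl rhodium hydride before the alkene inserts; insertion in the exo sense, leading to the five-membered ketone; poor facial selectivity in the hydride transfer; Lewis-acid hydrolysis of the enol ether by the cationic metal with adventitious water. Fallback, setting out from 6 and coming back at 7: thiol-catalysed radical-chain hydroacylation (tert-dodecanethiol 30 mol %, AIBN, chlorobenzene, 80 °C), a known acyl-radical cyclisation of alkenals that also works with enol ethers under polarity-reversal catalysis. The thiyl radical abstracts the formyl hydrogen, the aroyl radical closes 6-endo onto the CH2 terminus to a tertiary benzylic α-oxy radical, and the thiol reduces it, which should give the racemic flavanone 2-[2,4-bis(triisopropylsilyloxy)phenyl]-5-hydroxy-7-(triisopropylsilyloxy)-2,3-dihydro-4H-chromen-4-one F1. Resolution of F1 by preparative supercritical-fluid chromatography on a chiral stationary phase then supplies 7.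

2. Step 4. What may go wrong: dehydrobromination of the vinyl bromide to the aryl alkyne in hot carbonate; silyl transfer from the aryl silyl ethers to the caesium phenoxide; slow C–O bond formation at the hindered 1,1-disubstituted vinyl carbon; double vinylation. Fallback, setting out from 5 and coming back at 6: reversal of the coupling roles. Miyaura borylation of 5 (PdCl2(PPh3)2, PPh3, B2pin2, KOPh, toluene, 50 °C) should give 2-{1-[2,4-bis(triisopropylsilyloxy)phenyl]ethenyl}-4,4,5,5-tetramethyl-1,3,2-dioxaborolane F2. F2 is then joined to phenol 2 by a Chan–Lam oxidative coupling mediated by divalent copper (Cu(OAc)2, pyridine, 4 Å MS, CH2Cl2, air, rt), which runs at room temperature without carbonate base.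

3. Step 16. What may go wrong: competing endo approach; low facial selectivity on a diene flanked by two ortho oxygen substituents; sequestration of the boron promoter at the 5-OH/4-ketone site of the diene; slow cycloaddition through steric shielding by the neighbouring silyl ether. Fallback, setting out from 14 and 22 and coming back at 23: uncatalysed thermal [4+2] cycloaddition (toluene, sealed tube, 120–150 °C), the known promoter-free biomimetic variant. Because C-2 is already fixed as S, all four adducts are diastereomers of one another, so stereocontrol is handed to separation by preparative HPLC, which should isolate 23. This path makes no compound outside the list: none F0.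

**Further compounds**

F1 | step 5 | racemic 2-[2,4-bis(triisopropylsilyloxy)phenyl]-5-hydroxy-7-(triisopropylsilyloxy)-2,3-dihydro-4H-chromen-4-one | O=C1CC(c2ccc(O[Si](C(C)C)(C(C)C)C(C)C)cc2O[Si](C(C)C)(C(C)C)C(C)C)Oc2cc(O[Si](C(C)C)(C(C)C)C(C)C)cc(O)c21
F2 | step 4 | 2-{1-[2,4-bis(triisopropylsilyloxy)phenyl]ethenyl}-4,4,5,5-tetramethyl-1,3,2-dioxaborolane | C=C(B1OC(C)(C)C(C)(C)O1)c1ccc(O[Si](C(C)C)(C(C)C)C(C)C)cc1O[Si](C(C)C)(C(C)C)C(C)C
F0 | step 16 | none | none
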